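## Retrosynthetic overview

- The target has one ring, a 3,6-dihydro-2H-pyran (O1, C2, C3H2, C4H=C5(CH3), C6), with the dichlorinated C2′ arm on C2 and C7 (CHBr2) on C6. The plan rests on the ring alkene C4=C5 with C3 and C6 cis, read as a C4≡C5 alkyne between an epoxide-derived C3H2 and a propargylic C6 carbinol.
- C7 is taken back from CHBr2 to CHO to CH2OAc. The ring is closed late through O1–C6: the C2 hydroxyl attacks the C6/C7 dioxolanylium ion (6-exo) with inversion at C6.
- The C4=C5(CH3) alkene comes from the C4≡C5 alkyne by syn-hydrostannation (tin on C5) and Stille methylation.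
- The C3–C4 bond comes from the lithium acetylide of (4R)-4-ethynyl-2,2-dimethyl-1,3-dioxolane and BF3·OEt2 opening (2S)-2-[(2R)-1,2-dichloropropan-2-yl]oxirane at its CH2; no ring forms here.
- The epoxide comes from a Z-chloro allylic alcohol by Sharpless epoxidation (sets C2) and chloride opening with inversion (sets C2′); the alkyne comes from the (4S)-dioxolane ester.

Key step: step 9

Remark on the chemistry: atom labels in the Why lines (O1, C2–C7, C2′) are those of the target ring, with C7 the exocyclic carbon on C6 and C2′ the quaternary chlorinated carbon, and are kept for open-chain intermediates; compounds 1, 2 and 13 are assumed to be purchased.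

## Route

Step 1
Reactants: 1 (tert-butyldimethylsilyloxy)acetaldehyde; 2 ethyl 2-[bis(2,2,2-trifluoroethoxy)phosphoryl]propanoate
Product: 4 ethyl (2Z)-4-[(tert-butyldimethylsilyl)oxy]-2-methylbut-2-enoate, via potassium phosphonate carbanion 3 (not isolated)
Conditions: KN(SiMe3)2, 18-crown-6, THF, −78 °C
Reagents that add atoms: none
Why: Still–Gennari olefination: the bis(trifluoroethyl) phosphonate anion, kept free of potassium by the crown ether, adds to aldehyde 1 and eliminates faster than it equilibrates, so the trisubstituted enoate should form with the ester cis to the CH2OTBS group (Z), the geometry that later places CH2Cl and the carbinol carbon on the same side of the epoxide.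

Step 2
Reactants: 4 ethyl (2Z)-4-[(tert-butyldimethylsilyl)oxy]-2-methylbut-2-enoate
Product: 5 (2Z)-4-[(tert-butyldimethylsilyl)oxy]-2-methylbut-2-en-1-ol
Conditions: iBu2AlH, CH2Cl2, −78 °C; Rochelle salt
Reagents that add atoms: none
Why: iBu2AlH reduces the conjugated ester to the allylic alcohol by 1,2-hydride delivery at low temperature, leaving the silyl ether and the Z geometry untouched.

Step 3
Reactants: 5 (2Z)-4-[(tert-butyldimethylsilyl)oxy]-2-methylbut-2-en-1-ol
Product: 7 tert-butyl{[(2Z)-4-chloro-3-methylbut-2-en-1-yl]oxy}dimethylsilane, via allylic mesylate 6 (not isolated)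
Conditions: MsCl, 2,4,6-collidine, LiCl, DMF, 0 °C
Reagents that add atoms: lithium chloride, [Li+].[Cl-]
Why: Meyers-type allylic chlorination: the primary allylic mesylate is displaced in situ by chloride in a direct SN2 reaction, so neither allylic transposition nor loss of the Z geometry is expected, and the CH2Cl of the C2′ arm is installed while its carbon is still allylic and unhindered.

Step 4
Reactants: 7 tert-butyl{[(2Z)-4-chloro-3-methylbut-2-en-1-yl]oxy}dimethylsilane
Product: 8 (2Z)-4-chloro-3-methylbut-2-en-1-ol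
Conditions: CSA (cat.), MeOH, 0 °C
Reagents that add atoms: none
Why: Acid-catalysed methanolysis cleaves the primary TBS ether under conditions too mild and too cold to solvolyse the primary allylic chloride, and it avoids fluoride or base, which could close the Z-chloro alcohol to a dihydrofuran.

Step 5
Reactants: 8 (2Z)-4-chloro-3-methylbut-2-en-1-ol
Product: 9 [(2S,3S)-3-(chloromethyl)-3-methyloxiran-2-yl]methanol
Conditions: Ti(OiPr)4 (cat.), L-(+)-diethyl tartrate (cat.), t-BuOOH, 4 Å MS, CH2Cl2, −20 °C
Reagents that add atoms: tert-butyl hydroperoxide, CC(C)(C)OO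
Why: Sharpless asymmetric epoxidation of a 3,3-disubstituted allylic alcohol: the L-(+)-tartrate titanium complex delivers oxygen to the face that gives the (2S,3S)-epoxy alcohol, which sets the carbinol centre (future C2) directly and, through the Z geometry, the relative configuration needed at the tertiary carbon (future C2′).

Step 6
Reactants: 9 [(2S,3S)-3-(chloromethyl)-3-methyloxiran-2-yl]methanol
Product: 10 (2S,3R)-3,4-dichloro-3-methylbutane-1,2-diol
Conditions: TiCl(OiPr)3, CH2Cl2, 0 °C to rt
Reagents that add atoms: chlorotitanium triisopropoxide, CC(C)O[Ti](Cl)(OC(C)C)OC(C)C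
Why: Titanium-mediated C3-selective opening of a 2,3-epoxy alcohol: binding of the primary alkoxide and the epoxide oxygen to tetravalent titanium directs chloride to the distal, tertiary carbon in an SN2-type opening with inversion, which turns the (3S)-epoxide carbon into the (R)-tertiary chloride (C2′) and leaves the C2–O bond intact.

Step 7
Reactants: 10 (2S,3R)-3,4-dichloro-3-methylbutane-1,2-diol
Product: 12 (2S)-2-[(2R)-1,2-dichloropropan-2-yl]oxirane, via primary tosylate 11 (not isolated)
Conditions: TsCl, Bu2SnO (cat.), Et3N, CH2Cl2, 0 °C; then K2CO3, MeOH, 0 °C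
Reagents that add atoms: none
Why: Dibutyltin oxide-catalysed sulfonylation goes through the stannylene acetal and tosylates only the primary hydroxyl, and carbonate then closes the terminal epoxide by 3-exo-tet displacement of the primary sulfonate by the C2 alkoxide (configuration at C2 retained), a displacement that should outrun attack of the same alkoxide on the tertiary, inductively deactivated C2′–Cl.

Step 8
Reactants: 13 methyl (4S)-2,2-dimethyl-1,3-dioxolane-4-carboxylate
Product: 15 (4R)-4-ethynyl-2,2-dimethyl-1,3-dioxolane, via glyceraldehyde acetonide 14 (not isolated)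
Conditions: iBu2AlH, CH2Cl2, −78 °C; then MeOH, K2CO3, MeC(O)C(N2)P(O)(OMe)2, −78 °C to rt
Reagents that add atoms: dimethyl (1-diazo-2-oxopropyl)phosphonate, COP(=O)(OC)C(=[N+]=[N-])C(C)=O
Why: Half-reduction of the ester with iBu2AlH to the aluminium hemiacetal followed in the same flask by Ohira–Bestmann (Seyferth–Gilbert) homologation avoids isolating the configurationally labile α-alkoxy aldehyde 14; the stereocentre is not touched, and its descriptor changes from S to R only because the ethynyl group ranks below CH2O.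

Step 9
Reactants: 15 (4R)-4-ethynyl-2,2-dimethyl-1,3-dioxolane; 12 (2S)-2-[(2R)-1,2-dichloropropan-2-yl]oxirane
Product: 17 (2R,3S)-1,2-dichloro-6-[(4R)-2,2-dimethyl-1,3-dioxolan-4-yl]-2-methylhex-5-yn-3-ol, via lithium acetylide 16 (not isolated)
Conditions: n-BuLi, THF, −78 °C; BF3·OEt2, −78 °C; then 12, −78 °C; aq. NH4Cl
Reagents that add atoms: none
Why: Deprotonation of 15 gives lithium acetylide 16, which with BF3·OEt2 at −78 °C becomes an alkynylborate-type nucleophile that attacks the BF3-activated epoxide 12 at its CH2 terminus by SN2, forming the C3–C4 bond and releasing the C2 oxygen as a boron-bound alkoxide. The closest known reaction type is the Yamaguchi–Hirao alkynylation of terminal epoxides. No ring is closed and no stereocentre is made or broken: the C2–O bond, C2′ and the dioxolane carbon (future C6) are untouched, so the configurations set in steps 5, 6 and in ester 13 pass unchanged into 17. The step needs regioselectivity for CH2 over C2, which is secured by the quaternary C2′ next to C2 (neopentyl-type shielding) and by the inductive deactivation of C2 by the two chlorines. It also needs chemoselectivity over the alkyl chlorides, secured by the low temperature, the low basicity of the BF3-complexed acetylide, and the fact that one chloride is tertiary and the other neopentyl, so neither can undergo SN2. The alkoxide stays boron-bound until the cold NH4Cl quench, so it cannot displace the neighbouring C2′ chloride.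

Step 10
Reactants: 17 (2R,3S)-1,2-dichloro-6-[(4R)-2,2-dimethyl-1,3-dioxolan-4-yl]-2-methylhex-5-yn-3-ol
Product: 18 (2R,6S,7R)-7,8-dichloro-7-methyloct-3-yne-1,2,6-triol
Conditions: p-TsOH·H2O (cat.), MeOH, rt
Reagents that add atoms: none
Why: Acid-catalysed transacetalisation in methanol releases the C6/C7 diol; the tertiary chloride is protected against ionisation by its β-chloro and β-hydroxy substituents and the alkyne is inert.

Step 11
Reactants: 18 (2R,6S,7R)-7,8-dichloro-7-methyloct-3-yne-1,2,6-triol
Product: 19 (2S,3E,6S,7R)-7,8-dichloro-7-methyl-3-(tributylstannyl)oct-3-ene-1,2,6-triol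
Conditions: Bu3SnH, PdCl2(PPh3)2 (cat.), THF, 0 °C
Reagents that add atoms: tributyltin hydride, CCCC[SnH](CCCC)CCCC
Why: Palladium-catalysed hydrostannation adds H and SnBu3 to the same side of the C4≡C5 bond, and the inductive pull and coordination of the propargylic C6 hydroxyl (reinforced by the C7 hydroxyl) should place tin on C5 and hydrogen on C4, giving the E-alkenylstannane in which C3 and C6 are cis; unactivated alkyl chlorides are not reduced by Bu3SnH without a radical initiator.

Step 12
Reactants: 19 (2S,3E,6S,7R)-7,8-dichloro-7-methyl-3-(tributylstannyl)oct-3-ene-1,2,6-triol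
Product: 20 (2R,3Z,6S,7R)-7,8-dichloro-3,7-dimethyloct-3-ene-1,2,6-triol
Conditions: MeI, Pd(PPh3)4 (cat.), Cu(O2CC4H3S) (copper thiophene-2-carboxylate), [NBu4][Ph2PO2], DMF, rt
Reagents that add atoms: iodomethane, CI
Why: Stille-type C-methylation of an alkenylstannane: tin–copper exchange, assisted by the neighbouring C6 hydroxyl and driven by capture of Bu3Sn as its phosphinate, gives an alkenylcopper that is methylated by MeI under zerovalent palladium catalysis with retention of the alkene geometry, under neutral conditions that spare the free hydroxyls and the chlorohydrin.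

Step 13
Reactants: 20 (2R,3Z,6S,7R)-7,8-dichloro-3,7-dimethyloct-3-ene-1,2,6-triol
Product: 23 [(2S,6S)-6-[(2R)-1,2-dichloropropan-2-yl]-3-methyl-5,6-dihydro-2H-pyran-2-yl]methyl acetate, via cyclic orthoacetate 21 (not isolated), via dioxolanylium ion 22 (not isolated)
Conditions: MeC(OMe)3, PPTS (cat.), CH2Cl2, rt; then BF3·OEt2 (cat.), 0 °C
Reagents that add atoms: trimethyl orthoacetate, COC(C)(OC)OC
Why: One-pot orthoester–acetoxonium cyclisation of a 1,2,n-triol: the C6/C7 diol forms cyclic orthoacetate 21, BF3 ionises it to the 1,3-dioxolan-2-ylium ion 22, and the C2 hydroxyl attacks the allylic C6 from the face opposite the departing oxygen (6-exo-tet, SN2), closing the dihydropyran through O1–C6 with inversion (R to S at C6) and leaving C7 as its acetate, with no base in contact with the C2/C2′ chlorohydrin.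

Step 14
Reactants: 23 [(2S,6S)-6-[(2R)-1,2-dichloropropan-2-yl]-3-methyl-5,6-dihydro-2H-pyran-2-yl]methyl acetate
Product: 24 [(2S,6S)-6-[(2R)-1,2-dichloropropan-2-yl]-3-methyl-5,6-dihydro-2H-pyran-2-yl]methanol
Conditions: K2CO3 (cat.), MeOH, 0 °C
Reagents that add atoms: none
Why: Carbonate-catalysed transesterification with methanol removes the acetate; the C2 oxygen is now a ring ether, so no alkoxide can attack C2′–Cl.

Step 15
Reactants: 24 [(2S,6S)-6-[(2R)-1,2-dichloropropan-2-yl]-3-methyl-5,6-dihydro-2H-pyran-2-yl]methanol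
Product: 25 (2S,6S)-6-[(2R)-1,2-dichloropropan-2-yl]-3-methyl-5,6-dihydro-2H-pyran-2-carbaldehyde
Conditions: Dess–Martin periodinane, NaHCO3, CH2Cl2, 0 °C
Reagents that add atoms: none
Why: Dess–Martin oxidation under bicarbonate buffer gives the aldehyde without a base strong enough to enolise the allylic, α-alkoxy C6–H, and the crude aldehyde is used at once.

Step 16
Reactants: 25 (2S,6S)-6-[(2R)-1,2-dichloropropan-2-yl]-3-methyl-5,6-dihydro-2H-pyran-2-carbaldehyde
Product: 26 (2S,6S)-6-(dibromomethyl)-2-[(2R)-1,2-dichloropropan-2-yl]-5-methyl-3,6-dihydro-2H-pyran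
Conditions: P(OPh)3, Br2, CH2Cl2, −78 °C; then 25, −78 to 0 °C
Reagents that add atoms: bromine, BrBr
Why: Deoxygenative gem-dibromination of an aldehyde with the triphenyl phosphite–bromine reagent: the carbonyl oxygen is bound as an oxyphosphonium group and replaced by two bromides with formation of triphenyl phosphate, at low temperature, without base and without free bromine that could add to the C4=C5 alkene; C6 is not involved.

## Compound list

1 | (tert-butyldimethylsilyloxy)acetaldehyde | CC(C)(C)[Si](C)(C)OCC=O | starting material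
2 | ethyl 2-[bis(2,2,2-trifluoroethoxy)phosphoryl]propanoate | CCOC(=O)C(C)P(=O)(OCC(F)(F)F)OCC(F)(F)F | starting material
3 | potassium carbanion of phosphonate 2 | CCOC(=O)[C-](C)P(=O)(OCC(F)(F)F)OCC(F)(F)F.[K+] | intermediate
4 | ethyl (2Z)-4-[(tert-butyldimethylsilyl)oxy]-2-methylbut-2-enoate | CCOC(=O)/C(C)=C\CO[Si](C)(C)C(C)(C)C | intermediate
5 | (2Z)-4-[(tert-butyldimethylsilyl)oxy]-2-methylbut-2-en-1-ol | OC/C(C)=C\CO[Si](C)(C)C(C)(C)C | intermediate
6 | (2Z)-4-[(tert-butyldimethylsilyl)oxy]-2-methylbut-2-en-1-yl methanesulfonate | CS(=O)(=O)OC/C(C)=C\CO[Si](C)(C)C(C)(C)C | intermediate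
7 | tert-butyl{[(2Z)-4-chloro-3-methylbut-2-en-1-yl]oxy}dimethylsilane | ClC/C(C)=C\CO[Si](C)(C)C(C)(C)C | intermediate
8 | (2Z)-4-chloro-3-methylbut-2-en-1-ol | ClC/C(C)=C\CO | intermediate
9 | [(2S,3S)-3-(chloromethyl)-3-methyloxiran-2-yl]methanol | OC[C@@H]1O[C@]1(C)CCl | intermediate
10 | (2S,3R)-3,4-dichloro-3-methylbutane-1,2-diol | OC[C@H](O)[C@@](C)(Cl)CCl | intermediate
11 | (2S,3R)-3,4-dichloro-2-hydroxy-3-methylbutyl 4-methylbenzenesulfonate | Cc1ccc(cc1)S(=O)(=O)OC[C@H](O)[C@@](C)(Cl)CCl | intermediate
12 | (2S)-2-[(2R)-1,2-dichloropropan-2-yl]oxirane | C1O[C@@H]1[C@@](C)(Cl)CCl | intermediate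
13 | methyl (4S)-2,2-dimethyl-1,3-dioxolane-4-carboxylate | COC(=O)[C@@H]1COC(C)(C)O1 | starting material
14 | (4S)-2,2-dimethyl-1,3-dioxolane-4-carbaldehyde | O=C[C@@H]1COC(C)(C)O1 | intermediate
15 | (4R)-4-ethynyl-2,2-dimethyl-1,3-dioxolane | C#C[C@@H]1COC(C)(C)O1 | intermediate
16 | lithium acetylide of 15 | [Li]C#C[C@@H]1COC(C)(C)O1 | intermediate
17 | (2R,3S)-1,2-dichloro-6-[(4R)-2,2-dimethyl-1,3-dioxolan-4-yl]-2-methylhex-5-yn-3-ol | O[C@@H](CC#C[C@@H]1COC(C)(C)O1)[C@@](C)(Cl)CCl | intermediate
18 | (2R,6S,7R)-7,8-dichloro-7-methyloct-3-yne-1,2,6-triol | O[C@@H](CC#C[C@@H](O)CO)[C@@](C)(Cl)CCl | intermediate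
19 | (2S,3E,6S,7R)-7,8-dichloro-7-methyl-3-(tributylstannyl)oct-3-ene-1,2,6-triol | O[C@@H](C/C=C(/[Sn](CCCC)(CCCC)CCCC)[C@@H](O)CO)[C@@](C)(Cl)CCl | intermediate
20 | (2R,3Z,6S,7R)-7,8-dichloro-3,7-dimethyloct-3-ene-1,2,6-triol | O[C@@H](C/C=C(/C)[C@@H](O)CO)[C@@](C)(Cl)CCl | intermediate
21 | (2R,3S,5Z)-1,2-dichloro-6-[(4R)-2-methoxy-2-methyl-1,3-dioxolan-4-yl]-2-methylhept-5-en-3-ol (orthoester carbon as a mixture) | O[C@@H](C/C=C(/C)[C@@H]1COC(C)(OC)O1)[C@@](C)(Cl)CCl | intermediate
22 | (4R)-4-[(2Z,5S,6R)-6,7-dichloro-5-hydroxy-6-methylhept-2-en-2-yl]-2-methyl-1,3-dioxolan-2-ylium methoxytrifluoroborate | O[C@@H](C/C=C(/C)[C@@H]1COC(C)=[O+]1)[C@@](C)(Cl)CCl.CO[B-](F)(F)F | intermediate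
23 | [(2S,6S)-6-[(2R)-1,2-dichloropropan-2-yl]-3-methyl-5,6-dihydro-2H-pyran-2-yl]methyl acetate | CC1=CC[C@@H]([C@@](C)(Cl)CCl)O[C@@H]1COC(C)=O | intermediate
24 | [(2S,6S)-6-[(2R)-1,2-dichloropropan-2-yl]-3-methyl-5,6-dihydro-2H-pyran-2-yl]methanol | CC1=CC[C@@H]([C@@](C)(Cl)CCl)O[C@@H]1CO | intermediate
25 | (2S,6S)-6-[(2R)-1,2-dichloropropan-2-yl]-3-methyl-5,6-dihydro-2H-pyran-2-carbaldehyde | CC1=CC[C@@H]([C@@](C)(Cl)CCl)O[C@@H]1C=O | intermediate
26 | (2S,6S)-6-(dibromomethyl)-2-[(2R)-1,2-dichloropropan-2-yl]-5-methyl-3,6-dihydro-2H-pyran | CC1=CC[C@@H]([C@@](C)(Cl)CCl)O[C@@H]1C(Br)Br | target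

## Step count and risks

Total step count: 16. Longest linear sequence: 15 steps (steps 1–7 and 9–16); step 8 is the one-step branch to the alkyne.

Steps most likely to fail:

1. Step 11 (hydrostannation). Tin may be delivered in part to C4 instead of C5, because the C2 hydroxyl also polarises the alkyne, and the stannane may protodestannylate on purification. The fallback sets out from 17 and uses an alkoxide-directed, Fe(acac)3-catalysed syn-carbomagnesiation with MeMgBr (THF, −78 to 0 °C). The C2 magnesium alkoxide holds magnesium on C4 while methyl is delivered to C5 on the same side, and protonation gives (2R,3S,5Z)-1,2-dichloro-6-[(4R)-2,2-dimethyl-1,3-dioxolan-4-yl]-2-methylhept-5-en-3-ol F1. Methanolysis of the acetonide (p-TsOH, MeOH) then returns to the route at 20.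

2. Step 13 (ring closure). The allylic dioxolanylium ion may ionise further to an allyl cation before or after closure, eroding configuration at C6, or it may be captured at C7 or by methanol. The fallback sets out from 20 and goes through the vinyl epoxide. Tosylation of the primary hydroxyl (TsCl, Bu2SnO cat., Et3N) gives (2R,3Z,6S,7R)-7,8-dichloro-2,6-dihydroxy-3,7-dimethyloct-3-en-1-yl 4-methylbenzenesulfonate F2. K2CO3 in MeOH at 0 °C closes it, with retention at C6, to (2R,3S,5Z)-1,2-dichloro-2-methyl-6-[(2R)-oxiran-2-yl]hept-5-en-3-ol F3. CSA (cat.) in CH2Cl2 at −20 °C then lets the C2 hydroxyl open the epoxide at the allylic carbon with inversion, which returns to the route at 24.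

3. Step 16 (gem-dibromination). The bromo-oxyphosphonium intermediate may lose the acidic C6–H to give a bromo enol ether, or the aldehyde may epimerise at C6 before it reacts. The fallback sets out from 25 and converts it with hydrazine hydrate in EtOH into {[(2S,6S)-6-[(2R)-1,2-dichloropropan-2-yl]-3-methyl-5,6-dihydro-2H-pyran-2-yl]methylidene}hydrazine F4. CuBr2 and Et3N in MeOH at 0 °C then oxidise the hydrazone through the diazo compound to the gem-dibromide with loss of nitrogen, which returns to the route at 26.

Further compounds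
F1 | step 11 | (2R,3S,5Z)-1,2-dichloro-6-[(4R)-2,2-dimethyl-1,3-dioxolan-4-yl]-2-methylhept-5-en-3-ol | O[C@@H](C/C=C(/C)[C@@H]1COC(C)(C)O1)[C@@](C)(Cl)CCl
F2 | step 13 | (2R,3Z,6S,7R)-7,8-dichloro-2,6-dihydroxy-3,7-dimethyloct-3-en-1-yl 4-methylbenzenesulfonate | O[C@@H](C/C=C(/C)[C@@H](O)COS(=O)(=O)c1ccc(C)cc1)[C@@](C)(Cl)CCl
F3 | step 13 | (2R,3S,5Z)-1,2-dichloro-2-methyl-6-[(2R)-oxiran-2-yl]hept-5-en-3-ol | O[C@@H](C/C=C(/C)[C@@H]1CO1)[C@@](C)(Cl)CCl
F4 | step 16 | {[(2S,6S)-6-[(2R)-1,2-dichloropropan-2-yl]-3-methyl-5,6-dihydro-2H-pyran-2-yl]methylidene}hydrazine | CC1=CC[C@@H]([C@@](C)(Cl)CCl)O[C@@H]1C=NN
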